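**Assumption:** robustol has no stereocentre, axis or stable planar chirality (the SMILES carries no stereodescriptors), so it is made as the single achiral compound and no stereocontrol is needed.

## Retrosynthetic overview

1. Robustol ⇐ a tetrabromo-robustol (Br on all four ring carbons ortho to the C14 bridge) by fourfold C–Br hydrogenolysis; the bromines are traceless blocking groups.
2. Tetrabromo-robustol ⇐ the C2v-symmetric 1,14-bis(2,6-dibromo-3,5-dihydroxyphenyl)tetradecane by one intramolecular dehydrogenative phenol O–C coupling (λ3-iodane). This single step makes the diaryl ether, closes the 22-membered ring and turns two identical rings into the two different rings of the target.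
3. Symmetric tetrabromide ⇐ 1,14-bis(3,5-dihydroxyphenyl)tetradecane (4,6-dibromination of each resorcinol) ⇐ its tetramethyl ether (BBr3).
4. Tetramethyl ether ⇐ 1-bromo-3,5-dimethoxybenzene (×2) + tetradeca-1,13-diene by double hydroboration / B-alkyl Suzuki coupling.
5. Ring order: both benzene rings are bought; the macrocycle is the only ring formed (step 4).

## Forward route

**Step 1**
Reactants: 1, 1-bromo-3,5-dimethoxybenzene (2.2 equiv); 2, tetradeca-1,13-diene (1.0 equiv)
Product: 3, 1,14-bis(3,5-dimethoxyphenyl)tetradecane
Conditions: 2, 9-BBN-H (2.3 equiv), THF, 0 °C → rt; then 1, PdCl2(dppf) (5 mol %), 3 M aq K3PO4, THF–DMF, 65 °C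
Reagents that add atoms: none (9-BBN delivers only H; boron is lost)
Why: 9-BBN hydroborates both terminal alkenes with anti-Markovnikov selectivity, and the resulting bis(primary alkyl)borane undergoes a double B-alkyl Suzuki–Miyaura coupling with the aryl bromide to give the symmetric C14-linked bis-arene in one operation.

**Step 2**
Reactants: 3, 1,14-bis(3,5-dimethoxyphenyl)tetradecane
Product: 4, 5,5'-(tetradecane-1,14-diyl)bis(benzene-1,3-diol)
Conditions: BBr3 (6 equiv), CH2Cl2, −78 °C → rt; MeOH then H2O
Reagents that add atoms: none
Why: BBr3 cleavage of aryl methyl ethers is the standard way to unmask 5-alkylresorcinols (olivetol-type), and the saturated chain is inert.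

**Step 3**
Reactants: 4, 5,5'-(tetradecane-1,14-diyl)bis(benzene-1,3-diol)
Product: 5, 5,5'-(tetradecane-1,14-diyl)bis(4,6-dibromobenzene-1,3-diol)
Conditions: Br2 (4.05 equiv, slow addition), CH2Cl2–MeCN (4:1), −20 → 0 °C, dark; aq NaHSO3
Reagents that add atoms: bromine, BrBr
Why: electrophilic aromatic bromination of a 5-alkylresorcinol takes C4 and C6 (para to one OH, ortho to the other) before C2, as in the known preparation of 4,6-dibromo-olivetol. The bromines block every ring carbon next to the tether and deactivate the rings towards C–C coupling, which an unblocked bis-resorcinol would otherwise undergo in step 4.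

**Step 4**
Reactants: 5, 5,5'-(tetradecane-1,14-diyl)bis(4,6-dibromobenzene-1,3-diol)
Product: 6, tetrabromo-robustol (robustol bearing Br on the two ring carbons flanking the bridge on each ring; C26H32Br4O4)
Conditions: PhI(OAc)2 (1.05 equiv, syringe pump over 8 h), dry (CF3)2CHOH–CH2Cl2 (1:4), 1 mM in 5, −20 → 0 °C; aq Na2S2O3
Reagents that add atoms: none
Why: Proposed new method: one phenol of 5 exchanges onto iodine(III) to give an aryloxy-λ3-iodane (phenoxenium equivalent) whose other ortho carbon (C6) and para carbon (C4) carry Br, so the only open electrophilic carbon is C2 between the two oxygens; a hydroxyl of the other, identical ring (within reach through the C14 tether, with high dilution suppressing dimers) adds at C2, PhI and AcOH leave, and the 6-aryloxycyclohexa-2,4-dienone tautomerises at once to the aromatic diaryl ether; C-arylation is disfavoured because the nucleophilic ring's only free carbon would have to form a strained para,para'-bridged biaryl; since the rings are identical, either ring acting as electrophile gives the same product; closest known reaction types are the Yamamura oxidative macrocyclisation of o-halophenols to isodityrosine-type diaryl ethers (Tl(III) or anodic) and PIDA/PIFA dearomatising C–O bond formation on dibromophenols (spiroisoxazoline syntheses); expected yield 15–35%.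

**Step 5**
Reactants: 6, tetrabromo-robustol
Product: 7, robustol
Conditions: H2 (1 atm), 10% Pd/C, Et3N (6 equiv), MeOH–EtOAc, rt; dilute HCl work-up under N2
Reagents that add atoms: none (only H)
Why: Pd-catalysed hydrogenolysis removes aryl C–Br bonds (bromophenols are especially easy) while phenols, the diaryl ether and the alkyl chain are untouched, giving the target with no stereocentre to set.

## Compound list

1 | 1-bromo-3,5-dimethoxybenzene | COc1cc(Br)cc(OC)c1 | starting material
2 | tetradeca-1,13-diene | C=CCCCCCCCCCCC=C | starting material
3 | 1,14-bis(3,5-dimethoxyphenyl)tetradecane | COc1cc(CCCCCCCCCCCCCCc2cc(OC)cc(OC)c2)cc(OC)c1 | intermediate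
4 | 5,5'-(tetradecane-1,14-diyl)bis(benzene-1,3-diol) | Oc1cc(O)cc(CCCCCCCCCCCCCCc2cc(O)cc(O)c2)c1 | intermediate
5 | 5,5'-(tetradecane-1,14-diyl)bis(4,6-dibromobenzene-1,3-diol) | Oc1cc(O)c(Br)c(CCCCCCCCCCCCCCc2c(Br)c(O)cc(O)c2Br)c1Br | intermediate
6 | tetrabromo-robustol (Br on both ring carbons ortho to the bridge, on each ring) | Oc1c(Br)c2c(Br)c(c1)Oc1c(O)c(Br)c(c(Br)c1O)CCCCCCCCCCCCCC2 | intermediate
7 | robustol | Oc1cc2cc(c1)Oc1c(O)cc(cc1O)CCCCCCCCCCCCCC2 | target

## Summary

Total step count: 5
Longest linear sequence: 5 (fully linear)

**Steps most likely to fail, with fallbacks**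

1. **Step 4 (oxidative macro-etherification).** Risks are ipso attack at C–Br, oligomerisation, acetoxylation at C2 and over-oxidation of the product. Fallback: abandon oxidative C–H coupling for a halide-directed closure. Treat unbrominated 4 with I2/NaHCO3 (1 equiv, aq THF, 0 °C; C2-selective as for 2-iodoresorcinol) to give the mono-C2-iodide, then close by intramolecular Cu-catalysed Ullmann etherification (CuI, picolinic acid, K3PO4, DMSO, 90 °C, 1 mM), which gives 7 directly.
2. **Step 3 (fourfold regioselective bromination).** Risks are over-bromination at C2 or incomplete reaction, giving polar mixtures that are hard to separate. Fallback: change the order and the substrate. Brominate the tetramethyl ether 3 (NBS, MeCN), where the position between the two OMe groups is shielded and the products are non-polar and crystallisable, then demethylate with BBr3 to reach 5.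
3. **Step 5 (fourfold hydrodebromination).** Risks are stalling at partially brominated material or catalyst poisoning. Fallback: switch to a halophilic, non-catalytic reduction (Na2SO3, ascorbic acid, Et3N, MeOH–H2O, reflux), the method used to unblock dibromo-olivetol-derived cannabinoids.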